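**Strategy.** Everything rests on disconnecting the O1–C8a bond of ring B, so that the lactone oxygen is delivered last to a bare C8a–H of ring A. The handle is the para relationship between O7 and C4a. A phenol oxidant makes C4a electrophilic, the C2 carboxylate of a (3R)-3,3-diarylpropanoic acid is captured there as a spirolactone, and acid relays that oxygen to C8a with rearomatisation, closing ring B without disturbing C4. The precursor is the open acid whose ring A bears (lactone numbering) the free C7 phenol, a C5 benzyl ether and the C8 ketone chain. The distal phenol is a benzyl carbonate, so a single hydrogenolysis finishes the synthesis.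

Key step: step 8

Remark on the chemistry: lactone numbering (O1, C2–C4, C4a, C5–C8, C8a) is used throughout; once O5 is free, an opened lactone could reclose on O5 and place the acyl group at C6, so no lactone-opening step follows debenzylation, and the distal phenol is therefore a benzyl carbonate that leaves in the same neutral hydrogenolysis as the C5 benzyl ether.

**Route**

Step 1
Reactants: 1 resorcinol; 2 3-(4-hydroxyphenyl)propanoic acid
Product: 3 1-(2,4-dihydroxyphenyl)-3-(4-hydroxyphenyl)propan-1-one
Conditions: BF3·OEt2 (solvent), 90 °C; then aq NaOAc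
Reagents that add atoms: none
Why: Friedel–Crafts C-acylation (Nencki type) by the BF3-activated acid goes to C4 of resorcinol, ortho to one hydroxyl and para to the other, and the boron-chelated ortho-hydroxy ketone resists a second acylation.

Step 2
Reactants: 3 1-(2,4-dihydroxyphenyl)-3-(4-hydroxyphenyl)propan-1-one
Product: 4 1-[4-(benzyloxy)-2-hydroxyphenyl]-3-(4-hydroxyphenyl)propan-1-one
Conditions: BnBr (1.05 equiv), K2CO3 (1.05 equiv), acetone, 50 °C
Reagents that add atoms: benzyl bromide, BrCc1ccccc1
Why: Williamson etherification is selective because the hydroxyl para to the ketone is markedly the most acidic phenol, the ortho hydroxyl is locked in a hydrogen bond to the carbonyl, and the side-chain phenol is a much weaker acid.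

Step 3
Reactants: 4 1-[4-(benzyloxy)-2-hydroxyphenyl]-3-(4-hydroxyphenyl)propan-1-one
Product: 5 benzyl 4-{3-[4-(benzyloxy)-2-hydroxyphenyl]-3-oxopropyl}phenyl carbonate
Conditions: CbzCl (1.1 equiv), Et3N, CH2Cl2, 0 °C
Reagents that add atoms: benzyl chloroformate, O=C(Cl)OCc1ccccc1
Why: O-acylation with the chloroformate takes the only phenol that is not chelated, and the resulting carbonate makes the side-chain arene electron-poor for steps 4 and 8.

Step 4
Reactants: 5 benzyl 4-{3-[4-(benzyloxy)-2-hydroxyphenyl]-3-oxopropyl}phenyl carbonate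
Product: 6 benzyl 4-{3-[4-(benzyloxy)-2-hydroxy-5-iodophenyl]-3-oxopropyl}phenyl carbonate
Conditions: NIS (1.05 equiv), CF3CO2H (cat.), MeCN, 0 °C to rt
Reagents that add atoms: N-iodosuccinimide, O=C1CCC(=O)N1I
Why: Electrophilic aromatic iodination should go to the ring carbon para to the free phenol, ortho to the benzyl ether and meta to the ketone, in preference to the flanked position between the two oxygens and to the carbonate-deactivated side-chain ring.

Step 5
Reactants: 6 benzyl 4-{3-[4-(benzyloxy)-2-hydroxy-5-iodophenyl]-3-oxopropyl}phenyl carbonate; 7 tert-butyl acrylate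
Product: 8 tert-butyl (2E)-3-[2-(benzyloxy)-5-(3-{4-[(benzyloxycarbonyl)oxy]phenyl}propanoyl)-4-hydroxyphenyl]prop-2-enoate
Conditions: Pd(OAc)2 (5 mol %), P(o-tol)3 (10 mol %), Et3N, MeCN, 70 °C
Reagents that add atoms: none
Why: Mizoroki–Heck coupling (oxidative addition of the aryl iodide to zerovalent palladium, syn insertion of the acrylate, syn β-hydride elimination) gives the E-cinnamate, and the mild anhydrous amine conditions should leave the carbonate and the free phenol alone.

Step 6
Reactants: 8 tert-butyl (2E)-3-[2-(benzyloxy)-5-(3-{4-[(benzyloxycarbonyl)oxy]phenyl}propanoyl)-4-hydroxyphenyl]prop-2-enoate; 9 phenylboronic acid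
Product: 10 tert-butyl (3R)-3-[2-(benzyloxy)-5-(3-{4-[(benzyloxycarbonyl)oxy]phenyl}propanoyl)-4-hydroxyphenyl]-3-phenylpropanoate
Conditions: 9 (2.5 equiv), [RhCl(C2H4)2]2 (2.5 mol %), (S,S)-Ph-bod* [(1S,4S)-2,5-diphenylbicyclo[2.2.2]octa-2,5-diene] (5.5 mol %), aq KOH (6 mol %), 1,4-dioxane/H2O (10:1), 40 °C
Reagents that add atoms: none
Why: Hayashi–Miyaura asymmetric 1,4-addition, in which the phenylrhodium–diene complex adds to one face of the E-enoate and water protonates the oxa-π-allylrhodium; the (S,S) ligand is chosen on the expectation that, as in its enone additions, phenyl is delivered to the α-si face, which corresponds to R at C3 here (to be verified on the first batch, the (R,R) ligand being equally available).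

Step 7
Reactants: 10 tert-butyl (3R)-3-[2-(benzyloxy)-5-(3-{4-[(benzyloxycarbonyl)oxy]phenyl}propanoyl)-4-hydroxyphenyl]-3-phenylpropanoate
Product: 11 (3R)-3-[2-(benzyloxy)-5-(3-{4-[(benzyloxycarbonyl)oxy]phenyl}propanoyl)-4-hydroxyphenyl]-3-phenylpropanoic acid
Conditions: CF3CO2H/CH2Cl2 (1:4), 0 °C to rt
Reagents that add atoms: none
Why: Acidolysis of the tert-butyl ester (loss of isobutene) frees the acid under conditions that should spare the aryl benzyl ether, the benzyl carbonate and the stereocentre.

Step 8
Reactants: 11 (3R)-3-[2-(benzyloxy)-5-(3-{4-[(benzyloxycarbonyl)oxy]phenyl}propanoyl)-4-hydroxyphenyl]-3-phenylpropanoic acid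
Product: 13 (4R)-5-(benzyloxy)-8-(3-{4-[(benzyloxycarbonyl)oxy]phenyl}propanoyl)-7-hydroxy-4-phenyl-3,4-dihydro-2H-chromen-2-one, via spirodienone lactone 12 (not isolated)
Conditions: PhI(OCOCF3)2 (1.05 equiv), (CF3)2CHOH/CH2Cl2 (1:1), 0 °C; then BF3·OEt2 (1.5 equiv), 0 °C to rt
Reagents that add atoms: none
Why: Ligand exchange of the C7 phenol on PhI(OCOCF3)2 and loss of PhI make ring A electrophilic at the para carbon C4a, where the tethered carboxylate closes the spiro γ-lactone of 12 by 5-exo-trig ipso attack. BF3·OEt2 then binds the dienone oxygen (chelated by the C8 acyl group), the lactone carboxylate bridges to the adjacent electron-poor C8a through an acyloxonium-type ion, the C4a–O bond breaks and loss of H-8a restores the arene, so ring B is closed by a 1,2-shift ring expansion of the five-membered lactone to the six-membered one, not by direct attack. The closest known chemistry is the trivalent-iodine ipso-spirolactonization of electron-rich 3-arylpropanoic acids with acid-promoted 1,2-acyloxy migration (a dienone–phenol rearrangement of the quinol-ester kind). The spiro carbon is the only new stereocentre and is transient, so both epimers give the same lactone, and no bond to C4 is made or broken. The step needs oxidation at ring A only, secured by the single free phenol and the carbonate on the other arene, and a shift towards C8a only, secured by the hydrogen there: a shift to C5 would leave a carbon bearing two oxygens that cannot lose a proton and therefore reverts.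

Step 9
Reactants: 13 (4R)-5-(benzyloxy)-8-(3-{4-[(benzyloxycarbonyl)oxy]phenyl}propanoyl)-7-hydroxy-4-phenyl-3,4-dihydro-2H-chromen-2-one
Product: 14 (4R)-5,7-dihydroxy-8-[3-(4-hydroxyphenyl)propanoyl]-4-phenyl-3,4-dihydro-2H-chromen-2-one
Conditions: H2 (1 atm), 10% Pd/C, EtOAc, rt
Reagents that add atoms: none
Why: Catalytic hydrogenolysis cleaves both benzylic C–O bonds, the carbonic half-ester losing CO2, under neutral conditions in which the lactone is never opened, so the acyl group should stay at C8 and C4 should stay R.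

**Compound list**

1 | resorcinol (benzene-1,3-diol) | Oc1cccc(O)c1 | starting material
2 | 3-(4-hydroxyphenyl)propanoic acid | OC(=O)CCc1ccc(O)cc1 | starting material
3 | 1-(2,4-dihydroxyphenyl)-3-(4-hydroxyphenyl)propan-1-one | O=C(CCc1ccc(O)cc1)c1ccc(O)cc1O | intermediate
4 | 1-[4-(benzyloxy)-2-hydroxyphenyl]-3-(4-hydroxyphenyl)propan-1-one | O=C(CCc1ccc(O)cc1)c1ccc(OCc2ccccc2)cc1O | intermediate
5 | benzyl 4-{3-[4-(benzyloxy)-2-hydroxyphenyl]-3-oxopropyl}phenyl carbonate | O=C(CCc1ccc(OC(=O)OCc2ccccc2)cc1)c1ccc(OCc2ccccc2)cc1O | intermediate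
6 | benzyl 4-{3-[4-(benzyloxy)-2-hydroxy-5-iodophenyl]-3-oxopropyl}phenyl carbonate | O=C(CCc1ccc(OC(=O)OCc2ccccc2)cc1)c1cc(I)c(OCc2ccccc2)cc1O | intermediate
7 | tert-butyl acrylate (tert-butyl prop-2-enoate) | C=CC(=O)OC(C)(C)C | starting material
8 | tert-butyl (2E)-3-[2-(benzyloxy)-5-(3-{4-[(benzyloxycarbonyl)oxy]phenyl}propanoyl)-4-hydroxyphenyl]prop-2-enoate | CC(C)(C)OC(=O)/C=C/c1cc(C(=O)CCc2ccc(OC(=O)OCc3ccccc3)cc2)c(O)cc1OCc1ccccc1 | intermediate
9 | phenylboronic acid | OB(O)c1ccccc1 | starting material
10 | tert-butyl (3R)-3-[2-(benzyloxy)-5-(3-{4-[(benzyloxycarbonyl)oxy]phenyl}propanoyl)-4-hydroxyphenyl]-3-phenylpropanoate | CC(C)(C)OC(=O)C[C@H](c1ccccc1)c1cc(C(=O)CCc2ccc(OC(=O)OCc3ccccc3)cc2)c(O)cc1OCc1ccccc1 | intermediate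
11 | (3R)-3-[2-(benzyloxy)-5-(3-{4-[(benzyloxycarbonyl)oxy]phenyl}propanoyl)-4-hydroxyphenyl]-3-phenylpropanoic acid | OC(=O)C[C@H](c1ccccc1)c1cc(C(=O)CCc2ccc(OC(=O)OCc3ccccc3)cc2)c(O)cc1OCc1ccccc1 | intermediate
12 | (4R)-6-(benzyloxy)-9-(3-{4-[(benzyloxycarbonyl)oxy]phenyl}propanoyl)-4-phenyl-1-oxaspiro[4.5]deca-6,9-diene-2,8-dione (both epimers at the spiro carbon C5) | O=C1C[C@H](c2ccccc2)C2(O1)C=C(C(=O)CCc1ccc(OC(=O)OCc3ccccc3)cc1)C(=O)C=C2OCc1ccccc1 | intermediate
13 | (4R)-5-(benzyloxy)-8-(3-{4-[(benzyloxycarbonyl)oxy]phenyl}propanoyl)-7-hydroxy-4-phenyl-3,4-dihydro-2H-chromen-2-one | O=C1C[C@H](c2ccccc2)c2c(OCc3ccccc3)cc(O)c(C(=O)CCc3ccc(OC(=O)OCc4ccccc4)cc3)c2O1 | intermediate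
14 | (4R)-5,7-dihydroxy-8-[3-(4-hydroxyphenyl)propanoyl]-4-phenyl-3,4-dihydro-2H-chromen-2-one | O=C1C[C@H](c2ccccc2)c2c(O)cc(O)c(C(=O)CCc3ccc(O)cc3)c2O1 | target

**Step count and risk**

Total step count: 9. Longest linear sequence: 9 steps (1 and 2 to 14).

Steps most likely to fail:

Step 8. The hydrogen-bonded, ketone-deactivated phenol may be oxidised slowly, so that oxidation α to the ketone competes. The oxidised ring may lose the doubly benzylic C4 proton instead of being trapped (quinone methide formation, which would erase the stereocentre). Carbon instead of oxygen may migrate from C4a, or BF3·OEt2 may cleave the benzyl group from the vinylogous ester of 12. The fallback places the C8a oxygen in ring A from the start and closes ring B by acid-mediated hydroarylation and lactonization, followed by resolution; it sets out from 2 and comes back at 13. Acid 2 and commercial phloroglucinol (benzene-1,3,5-triol) are condensed in BF3·OEt2 to phloretin F1. BnBr/K2CO3 alkylates the most acidic hydroxyl, para to the ketone, to give 1-[4-(benzyloxy)-2,6-dihydroxyphenyl]-3-(4-hydroxyphenyl)propan-1-one F2. Benzyl chloroformate/Et3N converts the side-chain phenol into benzyl 4-{3-[4-(benzyloxy)-2,6-dihydroxyphenyl]-3-oxopropyl}phenyl carbonate F3. Warming F3 with (E)-cinnamic acid in CF3CO2H should alkylate one of the two equivalent free ring carbons; the adjacent free phenol, the only one next to the new chain, then lactonizes to give the racemic lactone F4. Preparative chromatography on a chiral stationary phase then gives 13.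

Step 6. The aqueous base may hydrolyse the aryl carbonate, the partly ionised para phenol may slow the conjugate addition, or facial selectivity may be insufficient for this ortho-alkoxy cinnamate. The fallback replaces asymmetric catalysis by a base-free racemic addition and resolution; it sets out from 8 and comes back at 10. Cinnamate 8 and 9 with [Rh(OH)(C8H12)]2 (C8H12 = cycloocta-1,5-diene) in 1,4-dioxane/H2O without added base should give the racemic tert-butyl 3,3-diarylpropanoate F5, which is separated by preparative chromatography on a chiral stationary phase to give 10.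

Step 4. Iodination may go partly to the position between the two oxygens of ring A, or a second iodine may be taken up. The fallback buys the halogen in place; it is held in reserve because it needs acylation of a halogenated resorcinol and a hotter Heck reaction of a less reactive aryl bromide. It sets out from 2 and comes back at 8. Acid 2 and commercial 4-bromoresorcinol (4-bromobenzene-1,3-diol) in BF3·OEt2 at 90 °C give 1-(5-bromo-2,4-dihydroxyphenyl)-3-(4-hydroxyphenyl)propan-1-one F6, acylation going to the only carbon that is ortho to one hydroxyl and para to the other. BnBr/K2CO3 gives 1-[4-(benzyloxy)-5-bromo-2-hydroxyphenyl]-3-(4-hydroxyphenyl)propan-1-one F7. Heck coupling with 7 (Pd(OAc)2, P(o-tol)3, Et3N, DMF, 110 °C) gives tert-butyl (2E)-3-{2-(benzyloxy)-4-hydroxy-5-[3-(4-hydroxyphenyl)propanoyl]phenyl}prop-2-enoate F8. Benzyl chloroformate/Et3N on the side-chain phenol then gives 8.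

**Further compounds**

F1 | step 8 | phloretin, 3-(4-hydroxyphenyl)-1-(2,4,6-trihydroxyphenyl)propan-1-one | O=C(CCc1ccc(O)cc1)c1c(O)cc(O)cc1O
F2 | step 8 | 1-[4-(benzyloxy)-2,6-dihydroxyphenyl]-3-(4-hydroxyphenyl)propan-1-one | O=C(CCc1ccc(O)cc1)c1c(O)cc(OCc2ccccc2)cc1O
F3 | step 8 | benzyl 4-{3-[4-(benzyloxy)-2,6-dihydroxyphenyl]-3-oxopropyl}phenyl carbonate | O=C(CCc1ccc(OC(=O)OCc2ccccc2)cc1)c1c(O)cc(OCc2ccccc2)cc1O
F4 | step 8 | racemic 5-(benzyloxy)-8-(3-{4-[(benzyloxycarbonyl)oxy]phenyl}propanoyl)-7-hydroxy-4-phenyl-3,4-dihydro-2H-chromen-2-one | O=C1CC(c2ccccc2)c2c(OCc3ccccc3)cc(O)c(C(=O)CCc3ccc(OC(=O)OCc4ccccc4)cc3)c2O1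
F5 | step 6 | racemic tert-butyl 3-[2-(benzyloxy)-5-(3-{4-[(benzyloxycarbonyl)oxy]phenyl}propanoyl)-4-hydroxyphenyl]-3-phenylpropanoate | CC(C)(C)OC(=O)CC(c1ccccc1)c1cc(C(=O)CCc2ccc(OC(=O)OCc3ccccc3)cc2)c(O)cc1OCc1ccccc1
F6 | step 4 | 1-(5-bromo-2,4-dihydroxyphenyl)-3-(4-hydroxyphenyl)propan-1-one | O=C(CCc1ccc(O)cc1)c1cc(Br)c(O)cc1O
F7 | step 4 | 1-[4-(benzyloxy)-5-bromo-2-hydroxyphenyl]-3-(4-hydroxyphenyl)propan-1-one | O=C(CCc1ccc(O)cc1)c1cc(Br)c(OCc2ccccc2)cc1O
F8 | step 4 | tert-butyl (2E)-3-{2-(benzyloxy)-4-hydroxy-5-[3-(4-hydroxyphenyl)propanoyl]phenyl}prop-2-enoate | CC(C)(C)OC(=O)/C=C/c1cc(C(=O)CCc2ccc(O)cc2)c(O)cc1OCc1ccccc1
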